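**Strategy.** The cycloheptene ring (azulene locants C3a, C4–C8, C8a) is treated as a benzene ring plus one carbon: its C4 oxygen and C6 methyl are those of m-cresol. In the key step a diazoethyl ketone, whose phenol oxygen (future C4–O) and tertiary carbinol oxygen (C3–O) are tied into a di-tert-butylsilylene ring, undergoes an intramolecular Buchner reaction. One operation dearomatises the arene, expands it to the seven-membered ring, closes the cyclopentanone and sets the quaternary C8a methyl, the tether fixing regio- and diastereoselectivity. The liberated C3 hydroxyl then directs hydride to both flanking ketones, and a 1,4-hydrogenation and bis-angeloylation finish the route.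

Key step: step 6

Remark (locants): azulene numbering is used for all bicyclic compounds: C1–C3 in the five-membered ring, C3a and C8a at the ring fusion, C4–C8 in the seven-membered ring.
Remark (assumption): the (S,S)-allylsilane 5 is taken to deliver the (R)-carbinol; if the sense of induction is the opposite, its commercial (R,R)-antipode is used and nothing else changes.

Step 1
Reactants: 1 3-methylphenol (m-cresol); 2 2-methylpropanoyl chloride
Product: 4 1-(2-hydroxy-4-methylphenyl)-2-methylpropan-1-one, via 3-methylphenyl isobutyrate 3 (not isolated)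
Conditions: neat, 80 °C (−HCl); then AlCl3 (1.5 equiv), 140 °C; ice/aq. HCl
Reagents that add atoms: 2-methylpropanoyl chloride, CC(C)C(=O)Cl
Why: O-acylation followed by thermal ortho-Fries rearrangement, in which the high temperature favours the chelated ortho-hydroxy ketone and, of the two ortho positions, the unhindered one para to the methyl group is acylated.

Step 2
Reactants: 4 1-(2-hydroxy-4-methylphenyl)-2-methylpropan-1-one; 5 (3aS,7aS)-2-allyl-1,3-bis(4-bromobenzyl)-2-chlorooctahydro-1H-1,3,2-benzodiazasilole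
Product: 6 2-[(3R)-3-hydroxy-2-methylhex-5-en-3-yl]-5-methylphenol
Conditions: 5 (1.5 equiv), PhMe, 40 °C; 1 M HCl work-up; crystallisation to raise the ee
Reagents that add atoms: allylchlorosilane 5, C=CC[Si]1(Cl)N(Cc2ccc(Br)cc2)[C@H]2CCCC[C@@H]2N1Cc1ccc(Br)cc1
Why: Strained-silacycle allylation of a 2-hydroxyaryl ketone, a reaction type established for hindered α-branched ketones of this class: the phenol displaces chloride on silicon, the Lewis-acidic silane binds the ketone and transfers allyl internally through a chair transition state, so the diamine backbone sets the (R)-carbinol.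

Step 3
Reactants: 6 2-[(3R)-3-hydroxy-2-methylhex-5-en-3-yl]-5-methylphenol; 7 di-tert-butylsilanediyl bis(trifluoromethanesulfonate)
Product: 8 (4R)-2,2-di-tert-butyl-7-methyl-4-(propan-2-yl)-4-(prop-2-en-1-yl)-4H-1,3,2-benzodioxasiline
Conditions: 2,6-lutidine, CH2Cl2, 0 → 40 °C
Reagents that add atoms: di-tert-butylsilyl bis(triflate) 7, CC(C)(C)[Si](OS(=O)(=O)C(F)(F)F)(OS(=O)(=O)C(F)(F)F)C(C)(C)C
Why: Silylene formation across the 1,3-related phenol and tertiary alcohol closes a six-membered ring that masks both oxygens in one step and ties the carbinol oxygen to the arene oxygen for the key step.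

Step 4
Reactants: 8 (4R)-2,2-di-tert-butyl-7-methyl-4-(propan-2-yl)-4-(prop-2-en-1-yl)-4H-1,3,2-benzodioxasiline
Product: 10 [(4R)-2,2-di-tert-butyl-7-methyl-4-(propan-2-yl)-4H-1,3,2-benzodioxasilin-4-yl]acetic acid, via aldehyde 9 (not isolated)
Conditions: O3, CH2Cl2, −78 °C (Sudan III end point); PPh3, → 23 °C; then NaClO2, NaH2PO4, 2-methylbut-2-ene, t-BuOH/H2O, 0 → 23 °C
Reagents that add atoms: ozone, [O-][O+]=O; sodium chlorite, [Na+].[O-]Cl=O
Why: Ozonolysis of the only alkene with reductive work-up followed by Pinnick oxidation; the terminal alkene reacts far faster with ozone than the arene, and buffered chlorite with a hypochlorite scavenger leaves the aryl silyl ether untouched.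

Step 5
Reactants: 10 [(4R)-2,2-di-tert-butyl-7-methyl-4-(propan-2-yl)-4H-1,3,2-benzodioxasilin-4-yl]acetic acid; 11 diazoethane
Product: 13 3-diazo-1-[(4R)-2,2-di-tert-butyl-7-methyl-4-(propan-2-yl)-4H-1,3,2-benzodioxasilin-4-yl]butan-2-one, via acid chloride 12 (not isolated)
Conditions: (COCl)2, cat. DMF, CH2Cl2, 0 → 23 °C, evaporate; then CH3CHN2 (3.5 equiv, ethereal, freshly made from N-ethyl-N-nitrosourea/KOH), Et2O, −20 → 0 °C
Reagents that add atoms: diazoethane 11, CC=[N+]=[N-]
Why: Acylation of diazoethane by the acid chloride (diazoketone synthesis of the Arndt–Eistert type), the excess diazoalkane consuming the HCl so that neither the silylene nor the diazoketone meets acid.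

Step 6
Reactants: 13 3-diazo-1-[(4R)-2,2-di-tert-butyl-7-methyl-4-(propan-2-yl)-4H-1,3,2-benzodioxasilin-4-yl]butan-2-one
Product: 15 (3R,8aR)-3,4-[(di-tert-butylsilanediyl)bis(oxy)]-6,8a-dimethyl-3-(propan-2-yl)-3,8a-dihydroazulen-1(2H)-one (cycloheptatriene, C3a=C4, C5=C6, C7=C8), via norcaradiene 14 (not isolated)
Conditions: Rh2(OAc)4 (1 mol%), CH2Cl2, reflux, slow addition of 13 at high dilution
Reagents that add atoms: none
Why: Intramolecular Buchner reaction: the rhodium carbenoid cyclopropanates the ipso/ortho bond C4a–C5 of the arene to give norcaradiene 14, whose disrotatory 6π electrocyclic opening breaks the former aromatic C4a–C5 bond and so inserts the carbenoid carbon, turning the six ring carbons into the seven of the cycloheptatriene. The closest known type is the Rh(II)-catalysed cyclisation of 2-diazo-5-arylpentan-3-ones to 8a-methyl-3,4-dihydroazulen-1(2H)-ones. The cyclopentanone closes by [2+1] cycloaddition (carbenoid carbon to the ipso carbon, the ring running through C=O, CH2 and the carbinol carbon), and the seven-membered ring forms by electrocyclic ring expansion of the cyclopropane-fused cyclohexadiene. The new quaternary centre C8a is controlled by the (R)-carbinol through the silylene: the ring holds the carbinol oxygen in the arene plane on the oxygen-bearing ortho side, so the pseudoaxial diazoketone arm can only bridge to the unsubstituted ortho carbon on the isopropyl side, which places the 8a-methyl syn to the C3 oxygen and anti to isopropyl. The step needs regioselectivity between the two ipso/ortho bonds, which the tether secures because the other bond is the substituted ring-fusion bond of the siline and would give a strained propellane; it also needs chemoselectivity over 1,5-C–H insertion into the isopropyl methine, 1,2-hydride shift from the carbenoid methyl and attack on the silyl ether oxygen, which is favoured by the electron-rich arene held under the carbenoid and by the tert-butyl groups shielding that oxygen. The quaternary C8a also excludes later 1,5-hydrogen shifts in the triene.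

Step 7
Reactants: 15 (3R,8aR)-3,4-[(di-tert-butylsilanediyl)bis(oxy)]-6,8a-dimethyl-3-(propan-2-yl)-3,8a-dihydroazulen-1(2H)-one
Product: 16 (3R,3aR,8aR)-3-hydroxy-6,8a-dimethyl-3-(propan-2-yl)-2,3,3a,8a-tetrahydroazulene-1,4-dione (C5=C6 and C7=C8; 3a-H trans to 8a-CH3)
Conditions: HF·pyridine, pyridine, THF, 0 → 23 °C; crude 15 used directly
Reagents that add atoms: none
Why: Fluoride cleavage of both Si–O bonds turns the cyclic silyl dienol ether into the C4 ketone and frees the tertiary alcohol; the new C3a–H is α to that ketone and therefore equilibrating, and it is expected to settle trans to the 8a-methyl, where the C4 carbonyl is anti to isopropyl and hydrogen-bonded to the cis C3 hydroxyl, the same isomer that protonation anti to the angular methyl gives.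

Step 8
Reactants: 16 (3R,3aR,8aR)-3-hydroxy-6,8a-dimethyl-3-(propan-2-yl)-2,3,3a,8a-tetrahydroazulene-1,4-dione
Product: 17 (1S,3R,3aS,4S,8aR)-6,8a-dimethyl-3-(propan-2-yl)-1,2,3,3a,4,8a-hexahydroazulene-1,3,4-triol
Conditions: Me4NBH(OAc)3 (8 equiv), MeCN/AcOH (1:1), −30 → 0 °C; aq. Rochelle salt/NaHCO3
Reagents that add atoms: none
Why: Evans–Saksena hydroxyl-directed reduction: the C3 hydroxyl exchanges onto boron and delivers hydride internally to each β-carbonyl from its own face, which should make the C1 and C4 carbinols both trans to the C3 hydroxyl (1,3-anti), while ketones without a β-hydroxyl are not reduced by this reagent.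

Step 9
Reactants: 17 (1S,3R,3aS,4S,8aR)-6,8a-dimethyl-3-(propan-2-yl)-1,2,3,3a,4,8a-hexahydroazulene-1,3,4-triol
Product: 18 (1S,3R,3aS,4S,8aR)-6,8a-dimethyl-3-(propan-2-yl)-1,2,3,3a,4,5,8,8a-octahydroazulene-1,3,4-triol
Conditions: (η6-naphthalene)Cr(CO)3 (15 mol%), H2 (70 atm), acetone, 40 °C
Reagents that add atoms: none
Why: Arene–chromium tricarbonyl-catalysed 1,4-hydrogenation of a conjugated diene: the Cr(CO)3 fragment binds only the cisoid C5=C6–C7=C8 diene and adds H2 across its termini, which leaves the single C6=C7 alkene and cannot reduce it further.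

Step 10
Reactants: 18 (1S,3R,3aS,4S,8aR)-6,8a-dimethyl-3-(propan-2-yl)-1,2,3,3a,4,5,8,8a-octahydroazulene-1,3,4-triol; 19 (2Z)-2-methylbut-2-enoic acid (angelic acid)
Product: 20 (1S,3R,3aS,4S,8aR)-3-hydroxy-6,8a-dimethyl-3-(propan-2-yl)-1,2,3,3a,4,5,8,8a-octahydroazulene-1,4-diyl bis[(2Z)-2-methylbut-2-enoate]
Conditions: 19 (6 equiv), 2,4,6-Cl3C6H2COCl, Et3N, PhMe, 23 °C; then 18, 80 °C (no DMAP)
Reagents that add atoms: (2Z)-2-methylbut-2-enoic acid 19, C/C=C(/C)C(=O)O
Why: Yamaguchi-type esterification through the 2,4,6-trichlorobenzoic mixed anhydride without a nucleophilic amine catalyst, conditions under which the (Z)-alkene of the angelate should not isomerise to tiglate; both secondary alcohols acylate while the hindered tertiary C3 hydroxyl stays free.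

**Compound list**
1 | 3-methylphenol (m-cresol) | Cc1cccc(O)c1 | starting material
2 | 2-methylpropanoyl chloride | CC(C)C(=O)Cl | starting material
3 | 3-methylphenyl 2-methylpropanoate | CC(C)C(=O)Oc1cccc(C)c1 | intermediate (not isolated)
4 | 1-(2-hydroxy-4-methylphenyl)-2-methylpropan-1-one | CC(C)C(=O)c1ccc(C)cc1O | intermediate
5 | (3aS,7aS)-2-allyl-1,3-bis(4-bromobenzyl)-2-chlorooctahydro-1H-1,3,2-benzodiazasilole | C=CC[Si]1(Cl)N(Cc2ccc(Br)cc2)[C@H]2CCCC[C@@H]2N1Cc1ccc(Br)cc1 | starting material
6 | 2-[(3R)-3-hydroxy-2-methylhex-5-en-3-yl]-5-methylphenol | C=CC[C@@](O)(C(C)C)c1ccc(C)cc1O | intermediate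
7 | di-tert-butylsilanediyl bis(trifluoromethanesulfonate) | CC(C)(C)[Si](OS(=O)(=O)C(F)(F)F)(OS(=O)(=O)C(F)(F)F)C(C)(C)C | starting material
8 | (4R)-2,2-di-tert-butyl-7-methyl-4-(propan-2-yl)-4-(prop-2-en-1-yl)-4H-1,3,2-benzodioxasiline | C=CC[C@]1(C(C)C)O[Si](C(C)(C)C)(C(C)(C)C)Oc2cc(C)ccc21 | intermediate
9 | [(4R)-2,2-di-tert-butyl-7-methyl-4-(propan-2-yl)-4H-1,3,2-benzodioxasilin-4-yl]acetaldehyde | O=CC[C@]1(C(C)C)O[Si](C(C)(C)C)(C(C)(C)C)Oc2cc(C)ccc21 | intermediate (not isolated)
10 | [(4R)-2,2-di-tert-butyl-7-methyl-4-(propan-2-yl)-4H-1,3,2-benzodioxasilin-4-yl]acetic acid | OC(=O)C[C@]1(C(C)C)O[Si](C(C)(C)C)(C(C)(C)C)Oc2cc(C)ccc21 | intermediate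
11 | diazoethane (generated from N-ethyl-N-nitrosourea) | CC=[N+]=[N-] | starting material
12 | [(4R)-2,2-di-tert-butyl-7-methyl-4-(propan-2-yl)-4H-1,3,2-benzodioxasilin-4-yl]acetyl chloride | ClC(=O)C[C@]1(C(C)C)O[Si](C(C)(C)C)(C(C)(C)C)Oc2cc(C)ccc21 | intermediate (not isolated)
13 | 3-diazo-1-[(4R)-2,2-di-tert-butyl-7-methyl-4-(propan-2-yl)-4H-1,3,2-benzodioxasilin-4-yl]butan-2-one | CC(=[N+]=[N-])C(=O)C[C@]1(C(C)C)O[Si](C(C)(C)C)(C(C)(C)C)Oc2cc(C)ccc21 | intermediate
14 | norcaradiene valence isomer of 15 (cis-fused cyclopropane C3a–C8–C8a on the arene face of the side arm; C3 R; 8a-CH3 syn to the C3 oxygen) | CC1=C[C@@H]2[C@@]3(C)C(=O)C[C@]4(C(C)C)O[Si](C(C)(C)C)(C(C)(C)C)OC(=C1)[C@]234 | intermediate (not isolated)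
15 | (3R,8aR)-3,4-[(di-tert-butylsilanediyl)bis(oxy)]-6,8a-dimethyl-3-(propan-2-yl)-3,8a-dihydroazulen-1(2H)-one | CC1=CC(O[Si](C(C)(C)C)(C(C)(C)C)O2)=C3[C@]2(C(C)C)CC(=O)[C@]3(C)C=C1 | intermediate
16 | (3R,3aR,8aR)-3-hydroxy-6,8a-dimethyl-3-(propan-2-yl)-2,3,3a,8a-tetrahydroazulene-1,4-dione | O=C1C=C(C)C=C[C@@]2(C)C(=O)C[C@@](O)(C(C)C)[C@H]12 | intermediate
17 | (1S,3R,3aS,4S,8aR)-6,8a-dimethyl-3-(propan-2-yl)-1,2,3,3a,4,8a-hexahydroazulene-1,3,4-triol | O[C@H]1C=C(C)C=C[C@@]2(C)[C@@H](O)C[C@@](O)(C(C)C)[C@H]12 | intermediate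
18 | (1S,3R,3aS,4S,8aR)-6,8a-dimethyl-3-(propan-2-yl)-1,2,3,3a,4,5,8,8a-octahydroazulene-1,3,4-triol | O[C@H]1CC(C)=CC[C@@]2(C)[C@@H](O)C[C@@](O)(C(C)C)[C@H]12 | intermediate
19 | (2Z)-2-methylbut-2-enoic acid (angelic acid) | C/C=C(/C)C(=O)O | starting material
20 | (1S,3R,3aS,4S,8aR)-3-hydroxy-6,8a-dimethyl-3-(propan-2-yl)-1,2,3,3a,4,5,8,8a-octahydroazulene-1,4-diyl bis[(2Z)-2-methylbut-2-enoate] | C/C=C(/C)C(=O)O[C@H]1CC(C)=CC[C@@]2(C)[C@@H](OC(=O)/C(C)=C\C)C[C@@](O)(C(C)C)[C@H]12 | target

**Total step count:** 10. **Longest linear sequence:** 10 steps (from m-cresol 1; fully linear).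

**Steps most likely to fail**

Step 6. The carbenoid may be diverted before it reaches the arene, by 1,2-hydride shift from its methyl group or by C–H insertion into the isopropyl methine, or the silylene-locked conformer may not hold the arm over the ring face. The fallback drops the tether and relies on allylic 1,3-strain between an ortho-methoxy group and the isopropyl group to select the same aryl rotamer. It sets out from 6. Methylation of the phenol (MeI, K2CO3, acetone) should give (3R)-3-(2-methoxy-4-methylphenyl)-2-methylhex-5-en-3-ol F1. Ozonolysis (O3; PPh3) should give the hydroxy aldehyde F2 and Pinnick oxidation the hydroxy acid F3. TMSOTf/Et3N should give the bis-silyl compound F4, oxalyl chloride with catalytic DMF the acid chloride F5, and diazoethane the TMS-protected diazoketone F6. Rh2(OAc)4 in refluxing CH2Cl2 should then give, through norcaradiene F7, the methoxy trienone F8. Dilute aqueous HCl in THF at 0 °C hydrolyses the methyl enol ether and the TMS ether and returns to the route at 16.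

Step 8. After the first hydride transfer the boron may stay chelated between the C1 and C3 oxygens, so that the less electrophilic dienone carbonyl is reduced slowly or not by internal delivery; the dienyl carbinol may also ionise in acetic acid.

Step 9. The chromium fragment may bind the hindered trisubstituted ring diene slowly, and a chromium-mediated 1,5-hydrogen shift from the C4 carbinol C–H may compete with hydrogen uptake. The fallback sets out from 17 and replaces catalytic hydrogenation by a dissolving-metal reduction (Li, NH3/THF, t-BuOH, −78 °C) of the triol as its lithium alkoxides. Electron transfer to the diene and protonation at its termini should add two hydrogens 1,4 and give 18 directly, where the fallback returns to the route; no new compound is made (F0).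

**Further compounds**
F1 | step 6 | (3R)-3-(2-methoxy-4-methylphenyl)-2-methylhex-5-en-3-ol | C=CC[C@@](O)(C(C)C)c1ccc(C)cc1OC
F2 | step 6 | (3R)-3-hydroxy-3-(2-methoxy-4-methylphenyl)-4-methylpentanal | O=CC[C@@](O)(C(C)C)c1ccc(C)cc1OC
F3 | step 6 | (3R)-3-hydroxy-3-(2-methoxy-4-methylphenyl)-4-methylpentanoic acid | OC(=O)C[C@@](O)(C(C)C)c1ccc(C)cc1OC
F4 | step 6 | trimethylsilyl (3R)-3-(2-methoxy-4-methylphenyl)-4-methyl-3-[(trimethylsilyl)oxy]pentanoate | C[Si](C)(C)OC(=O)C[C@@](O[Si](C)(C)C)(C(C)C)c1ccc(C)cc1OC
F5 | step 6 | (3R)-3-(2-methoxy-4-methylphenyl)-4-methyl-3-[(trimethylsilyl)oxy]pentanoyl chloride | ClC(=O)C[C@@](O[Si](C)(C)C)(C(C)C)c1ccc(C)cc1OC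
F6 | step 6 | (5R)-2-diazo-5-(2-methoxy-4-methylphenyl)-6-methyl-5-[(trimethylsilyl)oxy]heptan-3-one | CC(=[N+]=[N-])C(=O)C[C@@](O[Si](C)(C)C)(C(C)C)c1ccc(C)cc1OC
F7 | step 6 | norcaradiene valence isomer of F8 (cis-fused cyclopropane C3a–C8–C8a) | COC1=CC(C)=C[C@@H]2[C@@]3(C)C(=O)C[C@@](O[Si](C)(C)C)(C(C)C)[C@@]123
F8 | step 6 | (3R,8aR)-4-methoxy-6,8a-dimethyl-3-(propan-2-yl)-3-[(trimethylsilyl)oxy]-3,8a-dihydroazulen-1(2H)-one | COC1=C2[C@](O[Si](C)(C)C)(C(C)C)CC(=O)[C@]2(C)C=CC(C)=C1
F0 | step 9 | none | none
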